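The grey run carried 2.39 times the second substrate of the violet run, yet after 80.0 min it held less target, 9.6% against 12.8%. You charge starting material, second substrate and free catalyst, and you want the target at the end of dawn, dusk and summer.

the same everywhere: starting material 0.10 M; free catalyst 15 mM
- violet: second substrate 0.041 M; run made earlier
- grey: second substrate 0.098 M; run made earlier
- dawn: second substrate 0.0600 M; time 2.0 h
- dusk: second substrate 0.100 M; time 2.0 h
- summer: second substrate 0.150 M; time 2.0 h

| run | time / min | target / % |
|---|---|---|
| violet | 20.0 | 5.4 |
| violet | 40.0 | 9.0 |
| violet | 60.0 | 11.7 |
| violet | 80.0 | 12.8 |
| grey | 6.00 | 1.6 |
| grey | 15.0 | 4.0 |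
| grey | 40.0 | 5.7 |
| grey | 80.0 | 9.6 |

(scatter of a reading: 1 percentage point)

- amount of target at the end, in percent of the starting material charged for dawn, dusk, summer, in this order
- how that number moves from the first to the last of them (falls all the way / rises all the way / hardly changes / falls, then rises / rises, then falls)

- "hardly changes" means that all values lie within two and a half points (for a concentration: within two and a half percent of the largest)

How strongly does second substrate cost you target? Define n, the slope of ln(target at a fixed time) against ln(charge of second substrate), the other charges held equal. This is an apparent reaction order. The pair at 80.0 min gives n = −0.330.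

Does n hold up? Go round once more with the pair at 40.0 min, which gives −0.524. Those readings are smaller, so the same scatter of 1 percentage point weighs more on them, and I keep the later value.

What does n predict? If it holds at 2.0 h and out to the charge of summer, which lies beyond both runs, summer over dawn is 0.739, and dusk over dawn 0.845.

Where does the row stand? In the violet run, target grows as time to the power m = 0.623, read from its first and last readings. Carrying the violet run to 2.0 h and then along n, I reckon 14.5% for dawn and 10.7% for summer.

The forecast differs. It gives 13.5%, 11% and 9%, a summer-to-dawn ratio of 0.667, and says falls all the way. Its ground: “Second substrate therefore appears to inhibit, probably by tying up catalyst”.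

The flask gives 19.4%, 16.9% and 14.3%, and the row falls all the way. My dawn level stood below the flask's.

    starting material + free catalyst ⇌ catalyst intermediate A (K = 4.50 /M, k = 3.30 /M/s)
    catalyst intermediate A → free catalyst + target (k = 0.00140 /s)
    second substrate + free catalyst ⇌ catalyst intermediate B (K = 23.0 /M, k = 0.0450 /M/s)
    catalyst intermediate B → free catalyst + second product (k = 0.00170 /s)
    target ⇌ isomer of the product (K = 0.780, k = 4.20 × 10⁻⁴ /s)
    target → over-reaction product (k = 4.70 × 10⁻⁷ /s)

In the flask, summer over dawn is 0.737, against 0.739 from n, which carries the scatter of its readings. Dusk over dawn is 0.871, against 0.845. At the end of dawn, catalyst intermediate B holds 14.1% of the catalyst charged, and at the end of summer 36.5%. The row falls in part because second substrate binds free catalyst as catalyst intermediate B. Take that step away, both ways, and the change from dawn to summer goes from −5 points to 0 points.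

All runs were generated by integration on assumed constants; noise was put on by code.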